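**Reading time.** At 3.0 min I must say what stands in each flask, so I count what has gone, not only what has formed.

| flask | substrate | coupling partner | temperature | remark | time |
|---|---|---|---|---|---|
| north | 12 mM | 0.80 equiv | 65 °C | run made earlier |  |
| south-east | 12 mM | 0.40 equiv | 76 °C | run made earlier |  |
| north-east | 12 mM | 1.6 equiv | 65 °C | run made earlier |  |
| larch | 12 mM | 0.800 equiv (in portions, 2, over 2.5 min) | 70 °C | first portion at the start, last at 2.5 min | 3.0 min |
| maple | 12 mM | 0.800 equiv |  | everything together at the start at 40 °C, warmed to 70 °C at 2.5 min | 3.0 min |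
| oak | 12 mM (fed, over 2.5 min) | 0.800 equiv |  | the addition at 40 °C, then warmed to 70 °C; the feed brings no volume worth counting | 3.0 min |
| elm | 12 mM (fed, over 2.5 min) | 0.800 equiv | 70 °C | all else is in the flask from the start; the feed brings no volume worth counting | 3.0 min |
| ash | 12 mM | 0.800 equiv (fed, over 2.5 min) | 70 °C | all else is in the flask from the start; the feed brings no volume worth counting | 3.0 min |

north run (percent of the substrate charged)

| time / s | target / % | substrate / % |
|---|---|---|
| 10.0 | 10.7 | 83.8 |
| 12.0 | 12.1 | 82.9 |
| 20.0 | 21.1 | 74.4 |
| 30.0 | 24.9 | 65.2 |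
| 50.0 | 34.0 | 51.7 |
| 80.0 | 39.1 | 39.9 |
| 120 | 43.7 | 32.0 |

south-east run (percent of the substrate charged)

| time / min | target / % | substrate / % |
|---|---|---|
| 0.500 | 22.2 | 50.9 |
| 1.00 | 27.4 | 33.4 |
| 1.50 | 32.0 | 24.7 |
| 2.00 | 30.7 | 17.9 |
| 2.50 | 30.6 | 14.1 |
| 3.00 | 31.0 | 13.0 |
| 4.00 | 31.7 | 9.3 |

north-east run (percent of the substrate charged)

| time / min | target / % | substrate / % |
|---|---|---|
| 0.250 | 23.4 | 71.6 |
| 0.417 | 29.2 | 61.6 |
| 0.667 | 36.5 | 51.8 |
| 1.00 | 45.7 | 37.9 |
| 1.50 | 50.5 | 30.2 |
| 2.50 | 56.8 | 17.8 |
| 4.00 | 59.7 | 12.7 |

(standard deviation of a reading: 1 percentage point)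



1. which flask leads in amount of target, in percent of the substrate charged ("all alike" within 1.5 percentage points) (larch / maple / oak / elm / ash / all alike)
2. how much target is there at the end, in percent of the substrate charged: larch
3. how much target is there at the end, in percent of the substrate charged: maple
4. how much target is there at the end, in percent of the substrate charged: oak
5. how much target is there at the end, in percent of the substrate charged: elm
6. how much target is there at the end, in percent of the substrate charged: ash

**Two rates.** Substrate leaves by coupling, which gives target, and by a loss, which is the charge minus substrate left minus target. Their ratio, my split (a selectivity factor), comes straight from the readings. The north run at 50.0 s gives 2.38. The north-east run at 0.667 min, with twice the coupling partner, gives 3.12, so twice the partner multiplies the split by 1.31.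

**Going cold.** The south-east run at 0.500 min, raised by that factor to the north run's partner, gives 1.08, lower than the north run. Taking the logarithm of the split as straight in temperature, my rough rule, I get 1.66 at 70 °C and 14.2 at 40 °C: the split at 40 °C, target made per substrate lost otherwise. So I put maple in the lead, because its split at 40 °C is higher than at 70 °C.

**The forecast.** It differs from me: it leads with ash at 34% and gives maple 28% (23% to 34%), larch 32%, elm 23%, oak 20%: “Maple is slow when cold”.

**The flasks.** Maple leads with 44.9%; larch gives 35.1%, oak 34.5%, elm 32.0%, ash 30.6%.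

    substrate + coupling partner → target, rate k1*[substrate]^2*[coupling partner]^0.5 (k = 15.0 M⁻¹·⁵ s⁻¹, Ea = 41.0 kJ mol⁻¹)
    2 substrate → self-condensation product (k = 0.00110 M⁻¹ s⁻¹, Ea = 76.0 kJ mol⁻¹)
    substrate ⇌ dormant form (K = 6.80, k = 0.00680 s⁻¹, Ea = 95.0 kJ mol⁻¹, ΔH = 21.0 kJ mol⁻¹)
    (constants at 70 °C)

**The split.** At 2.50 min maple holds target 35.3% against dormant form 3.21%, a split of 11.0 against my 14.2. Forward coupling over forward dormant-form formation in maple runs from 16 at the start to 0.72 at 3.00 min, after the warming.

**Another flask.** Maple's end split of 3.39, carried to 2.00 equiv of partner by my factor, gives 4.85. The computed neighbour holds target 58.9% against dormant form 10.5%, a split of 5.61.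

All runs are calculated with made-up constants.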